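The route rests on closing pyran ring F of the lower (gallocatechin) unit between its C2 oxygen (O1) and aromatic carbon C8a of ring D. The precursor is an open-chain erythro (1R,2S)-1,3-diarylpropane-1,2-diol whose ring D is a 3-bromo-2-fluoro-4,6-bis(benzyloxy)phenyl group. Its benzylic alkoxide displaces fluoride by intramolecular SNAr. The step exploits the 1,3,5-oxygenation of ring D: the C5 and C7 oxygens are meta to C8a, so they tolerate the anionic σ-complex. No C–O bond at C2 or C3 is broken, so the diol becomes the 2,3-trans flavan with retention. The C8 bromine that assists closure then blocks C8 and steers the robinetinidol C4 cation to C6.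

Key step: step 6

Assumption: natural (+)-(2R,3R)-dihydrorobinetin and 3,4,5-tris(benzyloxy)benzaldehyde are taken as catalogue compounds. Flavanoid numbering is used throughout (rings A/C/B in the upper unit, D/F/E in the lower unit).

Step 1
Reactants: 1 1,3,5-trifluorobenzene
Product: 2 1,3-bis(benzyloxy)-5-fluorobenzene
Conditions: BnOH (2.1 equiv), NaH (2.2 equiv), NMP, 0 → 80 °C
Reagents that add atoms: benzyl alcohol, OCc1ccccc1
Why: Twofold SNAr, in which each C–F of 1 is activated by the two meta fluorines and reactivity falls with every F→OBn exchange, so the reaction can be held at the bis-ether.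

Step 2
Reactants: 2 1,3-bis(benzyloxy)-5-fluorobenzene
Product: 3 1,5-bis(benzyloxy)-2,4-dibromo-3-fluorobenzene
Conditions: NBS (2.05 equiv), MeCN, 0 °C → rt, dark
Reagents that add atoms: N-bromosuccinimide, O=C1CCC(=O)N1Br
Why: Electrophilic aromatic bromination, in which the two equivalent positions next to fluorine are each ortho/para to both benzyloxy groups and much less crowded than the position between them, so two equivalents should give the symmetric dibromide.

Step 3
Reactants: 4 3,4,5-tris(benzyloxy)benzaldehyde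
Product: 5 rac-1-[3,4,5-tris(benzyloxy)phenyl]prop-2-en-1-ol
Conditions: CH2=CHMgBr (1.2 equiv), THF, −20 → 0 °C; then H2O
Reagents that add atoms: vinylmagnesium bromide, C=C[Mg]Br
Why: Grignard 1,2-addition to a non-enolisable aldehyde, giving a racemic carbinol centre that is resolved in step 4.

Step 4
Reactants: 5 rac-1-[3,4,5-tris(benzyloxy)phenyl]prop-2-en-1-ol
Product: 6 (R)-[(2S)-oxiran-2-yl][3,4,5-tris(benzyloxy)phenyl]methanol (erythro epoxy alcohol)
Conditions: Ti(OiPr)4 (0.2 equiv), D-(−)-DIPT (0.25 equiv), t-BuOOH (0.45 equiv), 4 Å MS, CH2Cl2, −20 °C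
Reagents that add atoms: tert-butyl hydroperoxide, CC(C)(C)OO
Why: Sharpless kinetic resolution, in which D-(−)-DIPT makes the (S)-allylic alcohol the fast-reacting enantiomer and epoxidises it on the face that gives the erythro product, so one catalytic event sets both the carbinol centre (R in 6) and the oxirane centre (S) while the (R)-alcohol is left behind.

Step 5
Reactants: 3 1,5-bis(benzyloxy)-2,4-dibromo-3-fluorobenzene; 6 erythro epoxy alcohol
Product: 9 (1R,2S)-3-[4,6-bis(benzyloxy)-3-bromo-2-fluorophenyl]-1-[3,4,5-tris(benzyloxy)phenyl]propane-1,2-diol, via [4,6-bis(benzyloxy)-3-bromo-2-fluorophenyl]magnesium chloride 7 (not isolated), via chloromagnesium alkoxide of the epoxy alcohol 8 (not isolated)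
Conditions: 3 (1.3 equiv), i-PrMgCl·LiCl, THF, −20 °C; separately 6, i-PrMgCl (1.0 equiv), THF, −40 °C; combine, CuI (15 mol %), −20 → 0 °C; then H2O
Reagents that add atoms: none
Why: Bromine–magnesium exchange (turbo-Grignard) at one of two equivalent C–Br bonds, accelerated by the flanking F and OBn, followed by Cu(I)-catalysed SN2 opening at the terminal epoxide carbon, which touches neither stereocentre, so the erythro (1R,2S) relationship of 6 is carried into 9.

Step 6
Reactants: 9 (1R,2S)-diol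
Product: 11 (2R,3S)-5,7-bis(benzyloxy)-8-bromo-2-[3,4,5-tris(benzyloxy)phenyl]chroman-3-ol (8-bromo-5,7,3',4',5'-penta-O-benzylgallocatechin), via potassium C1 (benzylic) alkoxide of the diol 10 (not isolated)
Conditions: KHMDS (1.05 equiv), THF–DMPU (4:1), −20 → 45 °C
Reagents that add atoms: none
Why: KHMDS removes the more acidic benzylic hydroxyl proton of 9, alkoxide 10 adds to C8a–F to give a Meisenheimer σ-complex with its charge on C4a, C6 and C8, and fluoride then leaves (addition–elimination). The closest known reaction type is the alkoxide SNAr pyran closure of 3-(2-fluoro-4,6-dialkoxyphenyl)propanols used to make flavan-3-ols. Ring F closes in the 6-exo-trig mode, the C8a=C8 π bond lying outside the new ring. No stereocentre is created: the C2–O and C3–O bonds stay intact, so (1R,2S)-9 is translated with retention into the (2R,3S) 2,3-trans flavan, with no benzylic cation that could scramble C2. Two selectivities are needed: fluoride over bromide, secured because fluoride is the better SNAr nucleofuge and only C8a lies within reach of the tether while C8–Br lowers the barrier inductively; and six- over five-membered closure through O3, secured because one equivalent of base leaves the charge on the benzylic oxygen and only the three-atom tether lets oxygen approach C8a perpendicular to the ring plane. The C5 and C7 benzyloxy groups are meta to C8a and therefore stabilise the σ-complex inductively instead of opposing it.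

Step 7
Reactants: 12 (+)-dihydrorobinetin, (2R,3R)-3,7-dihydroxy-2-(3,4,5-trihydroxyphenyl)chroman-4-one
Product: 13 (2R,3R)-7-(benzyloxy)-3-hydroxy-2-[3,4,5-tris(benzyloxy)phenyl]chroman-4-one
Conditions: BnBr (4.4 equiv), K2CO3 (5 equiv), DMF, rt, Ar
Reagents that add atoms: benzyl bromide, BrCc1ccccc1
Why: Williamson etherification of the four phenols with a carbonate base too weak to alkylate the C3 alcohol, with room temperature and exclusion of air limiting retro-oxa-Michael ring opening so that the purchased C2 and C3 centres are kept.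

Step 8
Reactants: 13 tetra-O-benzyldihydrorobinetin
Product: 14 (2R,3S,4R)-7-(benzyloxy)-2-[3,4,5-tris(benzyloxy)phenyl]chromane-3,4-diol
Conditions: NaBH4, THF–EtOH, 0 °C
Reagents that add atoms: none
Why: Borohydride reduction of the chroman-4-one, in which axial hydride delivery to the half-chair with equatorial C2 aryl and C3 hydroxyl should give the equatorial alcohol (4R, 3,4-trans), a centre that is erased again in step 9.

Step 9
Reactants: 11 8-bromo-penta-O-benzylgallocatechin; 14 tetra-O-benzyl flavan-3,4-diol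
Product: 16 nona-O-benzyl-8-bromo-robinetinidol-(4α→6)-gallocatechin (upper unit 2R,3S,4S; lower unit 2R,3S; Br at C8 of ring D), via (2R,3S)-tetra-O-benzylflavan-4-yl cation 15 (not isolated)
Conditions: 11 (3 equiv, surplus recovered), BF3·OEt2 (0.3 equiv), 4 Å MS, CH2Cl2, −40 → −10 °C, slow addition of 14
Reagents that add atoms: none
Why: Friedel–Crafts flavanylation (dehydrative benzylic alkylation), in which BF3 ionises C4–OH of 14 to cation 15, stabilised by the para C7 oxygen and the ortho O1, and the trioxygenated ring D of 11, with C8 blocked by bromine, can only react at C6, the site that phloroglucinol-type D rings offer in preference to resorcinol-type A rings once C8 is occupied; attack anti to the C3 hydroxyl on the α face of the 2,3-trans half-chair sets C4 as S (3,4-trans, 4α).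

Step 10
Reactants: 16 protected, bromine-capped dimer
Product: 17 robinetinidol-(4α→6)-gallocatechin (target)
Conditions: H2 (1 atm), Pd(OH)2/C, Et3N (1.2 equiv), THF–MeOH–H2O, rt
Reagents that add atoms: none
Why: Catalytic hydrogenolysis cleaves the nine O-benzyl ethers and hydrodehalogenates C8–Br in the same operation, with Et3N taking up HBr, while the cyclic C2–O1 ethers and the C4–C6 bond should survive these mild conditions and no stereocentre is touched.

Compound list
1 | 1,3,5-trifluorobenzene | Fc1cc(F)cc(F)c1 | starting material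
2 | 1,3-bis(benzyloxy)-5-fluorobenzene | Fc1cc(OCc2ccccc2)cc(OCc2ccccc2)c1 | intermediate
3 | 1,5-bis(benzyloxy)-2,4-dibromo-3-fluorobenzene | Fc1c(Br)c(OCc2ccccc2)cc(OCc2ccccc2)c1Br | intermediate
4 | 3,4,5-tris(benzyloxy)benzaldehyde | O=Cc1cc(OCc2ccccc2)c(OCc2ccccc2)c(OCc2ccccc2)c1 | starting material
5 | rac-1-[3,4,5-tris(benzyloxy)phenyl]prop-2-en-1-ol | C=CC(O)c1cc(OCc2ccccc2)c(OCc2ccccc2)c(OCc2ccccc2)c1 | intermediate
6 | (R)-[(2S)-oxiran-2-yl][3,4,5-tris(benzyloxy)phenyl]methanol | C1[C@H](O1)[C@@H](c2cc(OCc3ccccc3)c(OCc3ccccc3)c(OCc3ccccc3)c2)O | intermediate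
7 | [4,6-bis(benzyloxy)-3-bromo-2-fluorophenyl]magnesium chloride | Cl[Mg]c1c(F)c(Br)c(OCc2ccccc2)cc1OCc1ccccc1 | intermediate
8 | chloromagnesium alkoxide of 6 | C1[C@H](O1)[C@@H](c2cc(OCc3ccccc3)c(OCc3ccccc3)c(OCc3ccccc3)c2)O[Mg]Cl | intermediate
9 | (1R,2S)-3-[4,6-bis(benzyloxy)-3-bromo-2-fluorophenyl]-1-[3,4,5-tris(benzyloxy)phenyl]propane-1,2-diol | Fc1c(Br)c(OCc2ccccc2)cc(OCc2ccccc2)c1C[C@H](O)[C@@H](c1cc(OCc2ccccc2)c(OCc2ccccc2)c(OCc2ccccc2)c1)O | intermediate
10 | potassium C1 (benzylic) alkoxide of 9 | Fc1c(Br)c(OCc2ccccc2)cc(OCc2ccccc2)c1C[C@H](O)[C@@H](c1cc(OCc2ccccc2)c(OCc2ccccc2)c(OCc2ccccc2)c1)[O-].[K+] | intermediate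
11 | (2R,3S)-5,7-bis(benzyloxy)-8-bromo-2-[3,4,5-tris(benzyloxy)phenyl]chroman-3-ol | Brc1c(OCc2ccccc2)cc(OCc2ccccc2)c2c1O[C@H](c1cc(OCc3ccccc3)c(OCc3ccccc3)c(OCc3ccccc3)c1)[C@@H](O)C2 | intermediate
12 | (+)-dihydrorobinetin, (2R,3R) | Oc1ccc2c(c1)O[C@H](c1cc(O)c(O)c(O)c1)[C@@H](O)C2=O | starting material
13 | (2R,3R)-7-(benzyloxy)-3-hydroxy-2-[3,4,5-tris(benzyloxy)phenyl]chroman-4-one | O(Cc1ccccc1)c1ccc2c(c1)O[C@H](c1cc(OCc3ccccc3)c(OCc3ccccc3)c(OCc3ccccc3)c1)[C@@H](O)C2=O | intermediate
14 | (2R,3S,4R)-7-(benzyloxy)-2-[3,4,5-tris(benzyloxy)phenyl]chromane-3,4-diol | O(Cc1ccccc1)c1ccc2c(c1)O[C@H](c1cc(OCc3ccccc3)c(OCc3ccccc3)c(OCc3ccccc3)c1)[C@@H](O)[C@@H]2O | intermediate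
15 | (2R,3S)-7-(benzyloxy)-3-hydroxy-2-[3,4,5-tris(benzyloxy)phenyl]chroman-4-yl cation | O(Cc1ccccc1)c1ccc2c(c1)O[C@H](c1cc(OCc3ccccc3)c(OCc3ccccc3)c(OCc3ccccc3)c1)[C@@H](O)[CH+]2 | intermediate
16 | nona-O-benzyl-8-bromo-robinetinidol-(4α→6)-gallocatechin | O(Cc1ccccc1)c1ccc2c(c1)O[C@H](c1cc(OCc3ccccc3)c(OCc3ccccc3)c(OCc3ccccc3)c1)[C@@H](O)[C@@H]2c1c(OCc2ccccc2)c(Br)c2c(c1OCc1ccccc1)C[C@H](O)[C@@H](c1cc(OCc3ccccc3)c(OCc3ccccc3)c(OCc3ccccc3)c1)O2 | intermediate
17 | robinetinidol-(4α→6)-gallocatechin | Oc1ccc2c(c1)O[C@H](c1cc(O)c(O)c(O)c1)[C@@H](O)[C@@H]2c1c(O)cc2c(c1O)C[C@H](O)[C@@H](c1cc(O)c(O)c(O)c1)O2 | target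

Total step count: 10. Longest linear sequence: 6 steps (steps 3, 4, 5, 6, 9 and 10, from 4).

Steps most likely to fail

First, step 9. C6 of 11 is flanked by two benzyloxy groups and deactivated by the bromine. The cation may therefore be intercepted by the resorcinol-type A ring of a second molecule of 14 or of the product (self-condensation). It may also be intercepted by a pyrogallol-type B/E ring, or be attacked with poor facial selectivity. The fallback caps both partners. It sets out from 14, where NBS (1 equiv, CH2Cl2, −78 °C) should brominate the open A-ring position C6 to give (2R,3S,4R)-7-(benzyloxy)-6-bromo-2-[3,4,5-tris(benzyloxy)phenyl]chromane-3,4-diol F1. BF3·OEt2-catalysed coupling of F1 with 11 should then give the doubly capped nona-O-benzyl-6,8''-dibromo dimer F2. The hydrogenolysis of step 10 (Et3N raised to 2.4 equiv) removes both bromines and comes back to the route at 17.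

Second, step 6. After proton transfer the ring may close through the C3 alkoxide to a five-membered ring, or fluoride displacement may be too slow to compete with decomposition. The fallback masks O3 before the closure. It sets out from 6.
- TBSCl/imidazole gives the O-TBS epoxide F3.
- Opening with 7 under CuI catalysis gives the C1-O-TBS, C2-hydroxy adduct F4.
- MOMCl/i-Pr2NEt (no alkoxide is formed, hence no O→O silyl migration) gives the C2-O-MOM ether F5.
- TBAF gives the free benzylic alcohol F6.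
- KHMDS in THF–DMPU closes this single nucleophile onto C8a to give the 3-O-MOM-8-bromoflavan F7.
- Catalytic HCl in MeOH–THF removes the acetal and comes back to the route at 11.

Third, step 5. The ortho-fluoroaryl Grignard reagent may be lost by elimination of magnesium fluoride (aryne formation). The magnesium epoxy-alkoxide may undergo Payne-type isomerisation, or the epoxide may be opened by halide. The fallback uses a protected epoxide and a Lewis-acid-assisted aryllithium at low temperature. It sets out from 6 and 3.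
- TESCl/imidazole converts 6 into the O-TES epoxide F8.
- n-BuLi (1.0 equiv, Et2O–THF, −78 °C) converts 3 into [4,6-bis(benzyloxy)-3-bromo-2-fluorophenyl]lithium F9.
- BF3·OEt2 at −78 °C joins the two at the terminal epoxide carbon to give the C1-O-TES adduct F10.
- AcOH–THF–H2O cleaves the silyl ether and comes back to the route at 9.

Further compounds
F1 | step 9 | (2R,3S,4R)-7-(benzyloxy)-6-bromo-2-[3,4,5-tris(benzyloxy)phenyl]chromane-3,4-diol | O(Cc1ccccc1)c1c(Br)cc2c(c1)O[C@H](c1cc(OCc3ccccc3)c(OCc3ccccc3)c(OCc3ccccc3)c1)[C@@H](O)[C@@H]2O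
F2 | step 9 | nona-O-benzyl-6,8''-dibromo-robinetinidol-(4α→6)-gallocatechin | O(Cc1ccccc1)c1c(Br)cc2c(c1)O[C@H](c1cc(OCc3ccccc3)c(OCc3ccccc3)c(OCc3ccccc3)c1)[C@@H](O)[C@@H]2c1c(OCc2ccccc2)c(Br)c2c(c1OCc1ccccc1)C[C@H](O)[C@@H](c1cc(OCc3ccccc3)c(OCc3ccccc3)c(OCc3ccccc3)c1)O2
F3 | step 6 | tert-butyldimethylsilyl ether of 6 | C1[C@H](O1)[C@@H](c2cc(OCc3ccccc3)c(OCc3ccccc3)c(OCc3ccccc3)c2)O[Si](C)(C)C(C)(C)C
F4 | step 6 | (1R,2S)-3-[4,6-bis(benzyloxy)-3-bromo-2-fluorophenyl]-1-(tert-butyldimethylsilyloxy)-1-[3,4,5-tris(benzyloxy)phenyl]propan-2-ol | Fc1c(Br)c(OCc2ccccc2)cc(OCc2ccccc2)c1C[C@H](O)[C@@H](c1cc(OCc2ccccc2)c(OCc2ccccc2)c(OCc2ccccc2)c1)O[Si](C)(C)C(C)(C)C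
F5 | step 6 | C2-O-methoxymethyl ether of F4 | Fc1c(Br)c(OCc2ccccc2)cc(OCc2ccccc2)c1C[C@H](OCOC)[C@@H](c1cc(OCc2ccccc2)c(OCc2ccccc2)c(OCc2ccccc2)c1)O[Si](C)(C)C(C)(C)C
F6 | step 6 | (1R,2S)-3-[4,6-bis(benzyloxy)-3-bromo-2-fluorophenyl]-2-(methoxymethoxy)-1-[3,4,5-tris(benzyloxy)phenyl]propan-1-ol | Fc1c(Br)c(OCc2ccccc2)cc(OCc2ccccc2)c1C[C@H](OCOC)[C@@H](c1cc(OCc2ccccc2)c(OCc2ccccc2)c(OCc2ccccc2)c1)O
F7 | step 6 | (2R,3S)-5,7-bis(benzyloxy)-8-bromo-3-(methoxymethoxy)-2-[3,4,5-tris(benzyloxy)phenyl]chromane | Brc1c(OCc2ccccc2)cc(OCc2ccccc2)c2c1O[C@H](c1cc(OCc3ccccc3)c(OCc3ccccc3)c(OCc3ccccc3)c1)[C@@H](OCOC)C2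
F8 | step 5 | triethylsilyl ether of 6 | C1[C@H](O1)[C@@H](c2cc(OCc3ccccc3)c(OCc3ccccc3)c(OCc3ccccc3)c2)O[Si](CC)(CC)CC
F9 | step 5 | [4,6-bis(benzyloxy)-3-bromo-2-fluorophenyl]lithium | [Li]c1c(F)c(Br)c(OCc2ccccc2)cc1OCc1ccccc1
F10 | step 5 | (1R,2S)-3-[4,6-bis(benzyloxy)-3-bromo-2-fluorophenyl]-1-(triethylsilyloxy)-1-[3,4,5-tris(benzyloxy)phenyl]propan-2-ol | Fc1c(Br)c(OCc2ccccc2)cc(OCc2ccccc2)c1C[C@H](O)[C@@H](c1cc(OCc2ccccc2)c(OCc2ccccc2)c(OCc2ccccc2)c1)O[Si](CC)(CC)CC
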